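**Minutes of the meeting on the dusk flask**

The analyst opened with the early times of the dusk flask, the very flask asked about: substrate fell quickly and target rose to a reading of 49.6 % at 2.50 h.

| flask | substrate | reagent | free catalyst | remark | time |
|---|---|---|---|---|---|
| dusk | 0.30 M | 0.70 equiv | 0.25 mol% | the very flask that is asked about, followed so far |  |
| flask | 0.30 M | 0.700 equiv | 0.25 mol% |  | 30 h |

- dusk (time / h: target / %, substrate / %): 1.33: 44.2, 47.2; 2.50: 49.6, 34.5; 4.00: 44.8, 32.0; 6.00: 35.3, 28.6; 10.0: 26.0, 29.1; 20.0: 23.0, 29.3

(standard deviation of a reading: 1 percentage point)

- south-west: change nothing and wait 30 h more
- south: at 30 h add reagent, 50.0 % of the amount charged, then wait 30 h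
- east: at 30 h take out 90 % of the released group then present, then wait 30 h
- north-west: at 30 h add free catalyst, 100 % of the amount charged, then wait 30 h

- the volume of additions can be left aside

* target, in percent of the substrate first charged, at 30 h
* the remedy with the largest gain of target, or "none" below 2 percentage points (south-west / south / east / north-west / none)
* target present, in percent of the substrate first charged, after south-west
* target present, in percent of the substrate first charged, after south

The analyst then pointed to a crossing at which control changes hands. From 6.00 h on the substrate readings of the dusk flask stand still near 29.3 %, so 70.7 % of the substrate has gone on a charge of 0.70 equiv, which marks reagent as the limiting reagent. Target keeps falling after that crossing, so the later readings show a split among products and no longer a feed.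

The analyst therefore proposed one quantity, the resting share: target over substrate converted, once target has levelled off. The reading at 20.0 h gives 32.5 %, with the scatter of 1 percentage point on each reading.

On this reckoning "now" and south-west both stay near 23.0 %. South adds half as much reagent again, good for 35.3 % of the substrate, more than the 29.3 % left. If the split holds whatever the amount converted, target after south equals the share itself, 32.5 %, a gain of 9.5 points. The analyst named south, having no reading of the released group to judge east.

The forecaster disagreed on the remedy. The forecast gave 22.8 % (21.3 % to 24.2 %) for now, 22.8 % (21.2 % to 24.2 %) after south-west and 28 % (25.5 % to 32 %) after south, below the analyst's figure. It chose east, at about 33, since the levelling “points to a reversible loss” involving the released group.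

**Result**

The dusk flask gives 21.6 % at 30 h, 21.6 % after south-west and 30.9 % after south. The best remedy is south, with the largest gain, 9.2 points, while east changes target by −0.025 points.

    reagent + catalyst intermediate A ⇌ catalyst intermediate B (K = 9.63 M⁻¹, k = 24.9 M⁻¹ min⁻¹)
    free catalyst + released group ⇌ idle complex (K = 2.53 M⁻¹, k = 0.568 M⁻¹ min⁻¹)
    target ⇌ isomer of the product (K = 2.24, k = 0.00302 min⁻¹)
    catalyst intermediate C → free catalyst + target (k = 51.9 min⁻¹)
    catalyst intermediate B ⇌ released group + catalyst intermediate C (K = 1.10 M, k = 296 min⁻¹)
    substrate + free catalyst → catalyst intermediate A (k = 904 M⁻¹ min⁻¹)

Target turns into isomer of the product with a half-life of 3.8 h by the forward step alone, short against the 30 h of the dusk flask. At 30.0 h that flask holds 21.6 % target beside 48.4 % isomer of the product, with reagent at 0 % and substrate at 29.7 %. The resting share as read, 32.5 %, applied to the substrate converted in that flask gives 22.8 % of target, and the flask holds 21.6 %. In the neighbour flask with 0.420 equiv of reagent, which ends with 57.8 % substrate, the share gives 13.7 %, and that flask holds 13.0 % target.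

(Readings and results were computed from invented constants; the scatter is artificial.)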